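The data stem from a simulated flask for substances that don't exist; scatter was added.

**The number.** A ratio of 10.7 carries this problem: the logarithm of the fraction of left-handed substrate left, over the logarithm of the fraction of right-handed substrate left, the selectivity factor. It is read at the last point of Saturday's run, so it carries that run's scatter. Freeze it, and the right-handed fraction left is the left-handed fraction raised to one over this factor. The excess then follows from one amount: how much left-handed substrate remains.

| setting | Friday's | Saturday's | north | north-west |
|---|---|---|---|---|
| left-handed substrate | 63 mM | 21 mM | 42 mM | 42 mM |
| right-handed substrate | 63 mM | 21 mM | 42 mM | 42 mM |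
| gas | 1.9 mM (held) | 1.9 mM (held) | 1.9 mM (held) | 1.9 mM (held) |
| free catalyst | 0.42 mM | 0.42 mM | 0.42 mM | 0.15 mM |
| remark | run made earlier | run made earlier |  |  |
| time |  |  | 10 d | 10 d |

- Friday's (time / d: right-handed substrate / %, left-handed substrate / %, left-handed product / %): 0.333: 48, 49, 1; 0.833: 48, 46, 3; 1.67: 52, 42, 9; 2.50: 50, 39, 10; 4.00: 48, 31, 14
- Saturday's (time / d: right-handed substrate / %, left-handed substrate / %, left-handed product / %): 0.250: 50, 47, 1; 0.500: 49, 46, 3; 1.04: 48, 36, 13; 1.67: 49, 31, 17; 4.00: 43, 10, 27

(each reading ± 1.5 percentage points)

1. the flask that ends with the higher excess of right-handed substrate over left-handed substrate among what is left of the two, or "neither" when 2 percentage points or less lies between them (north / north-west / neither)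
2. excess of right-handed substrate over left-handed substrate among what is left of the two at the end, north
3. excess of right-handed substrate over left-handed substrate among what is left of the two at the end, north-west

- free catalyst is single-handed; left-handed substrate and right-handed substrate are mirror images of each other, charged as a racemate, each of them at the stated concentration
- at the start none of the gas is in solution
- an excess is the difference of the two amounts in percent of their sum
- an excess is below zero if the other one leads
- no earlier run changes the charge of free catalyst; that part of a forecast is a guess

**First instants.** Saturday's left-handed substrate reads 46% at 0.500 d, then 36% at 1.04 d. A straight fall from the charge to that later reading stands at 43.3% at 0.500 d, 2.7 percentage points from the reading, whose scatter is 1.5 points. So count no lag, and start the clock at zero.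

**The middle.** Try the rule that equal fractions come at times proportional to the charge. Friday's run has 3.00 times Saturday's charge, and its 31% at 4.00 d maps to 1.33 d on Saturday's clock. Saturday's readings of 36% at 1.04 d and 31% at 1.67 d put that time near 33.7%, which is 2.7 points from Friday's reading, with a scatter of 1.5 points on each reading. So take the two runs to share one clock.

**The end.** North has twice Saturday's charge, so its 10 d maps to 5.00 d, past Saturday's last reading. Saturday's tail looks pseudo-first-order, falling at 0.486 d⁻¹. That leaves 12.3% of north's left-handed charge, and the factor makes this an excess of 73.9%.

For north-west, guess that the clock runs in proportion to the catalyst. That gives 1.79 d, a left-handed fraction of 58.6% and an excess of 23.7%. This reckoning therefore favours north.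

**The forecast.** The forecast also names north, with 83% for north and 29% for north-west, and it says: “Selectivity, from ln ratios of the two substrates, is about 11”. Its north figure stands above the 73.9% reckoned here, and its north-west figure above the 23.7% reckoned here.

**The flasks.** The simulation gives north, with 75.9% for north and 32.7% for north-west. The forecast's north figure is 7.1 points too high.

    free catalyst + left-handed substrate ⇌ catalyst intermediate A (K = 58.9 M⁻¹, k = 6720 M⁻¹ h⁻¹)
    free catalyst + right-handed substrate ⇌ catalyst intermediate B (K = 205 M⁻¹, k = 24800 M⁻¹ h⁻¹)
    reagent + catalyst intermediate A → free catalyst + left-handed product (k = 2440 M⁻¹ h⁻¹)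
    reagent + catalyst intermediate B → free catalyst + right-handed product (k = 38.1 M⁻¹ h⁻¹)
    left-handed product ⇌ right-handed product (k = 0.0137 h⁻¹)
    gas ⇌ reagent, rate k6*(csat - [reagent]) (kL = 0.794 h⁻¹)
    reagent ⇌ dormant form (K = 23.8, k = 0.157 h⁻¹)

**After the result.** North stopped with 12% of its left-handed charge unbound, and the factor 10.7 turns that into 74.5%, beside the 75.9% obtained. At equal reagent, catalyst intermediate A turns over 64.0 times as fast as catalyst intermediate B. Yet north-west at 10.0 d holds 79.2% of its catalyst as intermediate B, the resting state, and 11.1% as intermediate A. Read at 6.0 d, north-west has 66% of its left-handed charge unbound, which the factor turns into 18.3%, and that flask shows 18.9%.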